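The figure the meeting kept returning to was 0.0116 M⁻¹ min⁻¹, the mean constant of the beta run: the natural logarithm of [Q] charged over [Q] left at 84 min, divided by that time and by the mean of [X] over the run, which is a pseudo-first-order treatment of Q that turns a whole curve into one number.

| flask | Q | X | G | time |
|---|---|---|---|---|
| epsilon | 0.500 M | 1.00 M | 0.00250 M |  |
| beta | 0.250 M | 1.00 M | 0.00250 M |  |
| theta | 0.500 M | 1.00 M | 0.00750 M |  |
| alpha | 0.500 M | 1.50 M | 0.00250 M |  |
| eta | 0.110 M | 1.00 M | 0.00250 M | 84 min |

- epsilon run (time / min: [L] / M): 6.4: 0.0419; 19: 0.0973; 37: 0.1593; 59: 0.2145; 84: 0.2594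
- beta run (time / min: [L] / M): 6.4: 0.0194; 19: 0.0509; 37: 0.0890; 59: 0.1211; 84: 0.1486
- theta run (time / min: [L] / M): 6.4: 0.1324; 19: 0.2687; 37: 0.3566; 59: 0.4131; 84: 0.4438
- alpha run (time / min: [L] / M): 6.4: 0.0574; 19: 0.1406; 37: 0.2155; 59: 0.2738; 84: 0.3212

(each reading ± 0.002 M)

1. apparent order in [Q] of the starting rate, round the charge of the epsilon run (the rate where two percent of its Q have turned into L) (one fixed amount of L, the same in the runs compared)
2. apparent order in [X] of the starting rate, round the charge of the epsilon run (the rate where two percent of its Q have turned into L)
3. L in the eta run at 84 min, as a share of the Q charged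
4. which of these the readings show (the catalyst wakes slowly / the product ties up the catalyst / nothing beyond the main steps / the second partner kills the catalyst)

- Overall: Q + X -> L, with G as catalyst.
- Constant volume, constant temperature.
- Readings of a species count what is bound in complexes too.
- "The second partner" is X.
- An order is taken over about fifteen percent of the charge, up and down.

The first speaker reported that the same reckoning gives 0.0100 M⁻¹ min⁻¹ for epsilon and 0.00914 M⁻¹ min⁻¹ for alpha, and argued that the constant falls as the final [L] rises from 0.1486 M in beta through 0.2594 M in epsilon to 0.3212 M in alpha.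

A second member asked whether [X] harms the catalyst, since alpha, with the most [X], has the lowest of these constants, but the first speaker answered that beta and epsilon share their [X] and their times and still differ. She added that a straight line through beta and alpha, of slope 0.0143 M⁻² min⁻¹, passes epsilon at 0.0100 M⁻¹ min⁻¹, close to its reading.

A slow wake-up was dismissed as well, because the epsilon rate over the first interval, 0.00655 M min⁻¹, is faster than the 0.00180 M min⁻¹ over the last. The meeting therefore concluded that the product ties up the catalyst, and, since dividing by [Q] and [X] puts these runs on one line, reckoned first order in each.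

For eta, which has the [G] of those runs, the line was carried back to the mean constant at no L, 0.0137 M⁻¹ min⁻¹. A first guess of 0.7 of the charge as L gave 63.9%, and repeating with that share gave 64.3%.

The second member then asked what the mean [X] costs: the exact second-order integral for beta gives 0.0118 M⁻¹ min⁻¹, which is 1.42% above the mean value, and eta loses less [X], 0.0708 M, than beta's 0.1486 M.

The forecast gives 1 in [Q], 0.87 in [X], lower than the order reckoned here, 63.5% for eta and "the product ties up the catalyst", holding that "These values follow the amount of L formed, not elapsed time or [X]."

The flask gives orders of 1.0 in [Q] and 1.0 in [X], 64.0% for eta, and "the product ties up the catalyst". The fit with nothing beyond the main steps gives 58.1% for eta, with a residual of 5.2 in units of the scatter.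

    2 G ⇌ G2, settled at all times (296.0 M⁻¹)
    G2 + Q + X → L + G2 (24.60 M⁻² min⁻¹)
    G + L ⇌ GL, settled at all times (2.660 M⁻¹)

The eta result read as a mean constant is 0.0126 M⁻¹ min⁻¹, against 0.0127 M⁻¹ min⁻¹ on the line. At half of the Q charged, theta and epsilon hold the same [L], where the line gives 0.0102 M⁻¹ min⁻¹ for the [G] of epsilon, while the theta half-time of 16.8 min gives 0.0471 M⁻¹ min⁻¹. With 3.00 times the [G] of epsilon, theta therefore stands at 4.62 times the line value.

(The earlier runs and the new flask were generated by integration with made-up constants; scatter was added.)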